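**Retrosynthetic overview**

1. The biaryl bond C3'–C6'' is cut last (Suzuki–Miyaura): boronate 12 (unit 1) plus iodide 15 (unit 2). Unit 2, with all its rings and its stereocentre, comes from (2S)-sakuranetin by 4'-O-protection and C6 iodination.
2. In unit 1 the dihydropyranone ring (O1, C2, C3, C4, C4a, C8a) is never closed as a six-membered ring. It grows from the five-membered furanone ring (O1, C2, C4, C4a, C8a) of a benzofuran-3(2H)-one when C3, first an exocyclic CH2 radical on C2, is inserted between C2 and C4 (radical 1,2-acyl shift). The same step joins C2 to ring B and sets C2.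
3. Enabling feature: the C4 ketone sits between aromatic C4a and the C3 methylene, and C2 carries the ring oxygen O1. The exocyclic radical can therefore add to C4=O, and cleavage of the old C2–C4 bond leaves a C2 radical that the O1 lone pair stabilises and that chiral nickel can arylate.
4. Radical precursor 6: coumaranone 1 plus glyoxylic acid (supplies C3 and the carboxyl carbon later lost as CO2), hydrogenation, N-hydroxyphthalimide ester.
5. Ring order: ring A of unit 1 and rings A, B, C of unit 2 are bought; furanone to pyranone with ring B attached (step 4); biaryl union (step 8); global deprotection (step 9).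

Key step: step 4

Remark: (2S)-sakuranetin (13) is taken as the commercially available natural enantiomer; both stereocentres of the target are (S).
Remark: the sense of induction of the chiral nickel catalyst in step 4 cannot be predicted with certainty; the ligand antipode that delivers (2S) is meant by i-Pr-BiOX (4,4'-diisopropyl-4,4',5,5'-tetrahydro-2,2'-bioxazole).

**Route**

Step 1
Reactants: 1 4,6-dimethoxybenzofuran-3(2H)-one; 2 glyoxylic acid monohydrate
Product: 3 (Z)-2-(4,6-dimethoxy-3-oxobenzofuran-2(3H)-ylidene)acetic acid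
Conditions: H2SO4 (cat.), 1,4-dioxane, 80 °C
Reagents that add atoms: none
Why: Acid-catalysed aldol condensation (Knoevenagel type) of the doubly activated C2 methylene with the aldehyde of glyoxylic acid, a reaction type established for coumaranones and indanones; the Z alkene is expected and is removed in step 2.

Step 2
Reactants: 3 (Z)-2-(4,6-dimethoxy-3-oxobenzofuran-2(3H)-ylidene)acetic acid
Product: 4 rac-2-(4,6-dimethoxy-3-oxo-2,3-dihydrobenzofuran-2-yl)acetic acid
Conditions: H2 (1 atm), 10% Pd/C, EtOAc/MeOH, rt
Reagents that add atoms: none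
Why: Catalytic hydrogenation of the electron-poor exocyclic alkene should be much faster than reduction of the electron-rich aryl ketone; the new C2 stereocentre is left racemic on purpose because step 4 erases it.

Step 3
Reactants: 4 rac-2-(4,6-dimethoxy-3-oxo-2,3-dihydrobenzofuran-2-yl)acetic acid; 5 N-hydroxyphthalimide
Product: 6 rac-1,3-dioxoisoindolin-2-yl 2-(4,6-dimethoxy-3-oxo-2,3-dihydrobenzofuran-2-yl)acetate
Conditions: DIC, CH2Cl2, 0 °C to rt
Reagents that add atoms: none
Why: Carbodiimide esterification to the redox-active N-acyloxyphthalimide; no base is added, so enolisation of the ketone toward an enol lactone should be avoided.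

Step 4
Reactants: 6 rac-1,3-dioxoisoindolin-2-yl 2-(4,6-dimethoxy-3-oxo-2,3-dihydrobenzofuran-2-yl)acetate; 7 2-bromo-4-iodoanisole
Product: 11 (2S)-2-(3-bromo-4-methoxyphenyl)-5,7-dimethoxychroman-4-one, via primary alkyl radical 8 (not isolated), via cyclopropyloxyl radical 9 (not isolated), via chromanon-2-yl radical 10 (not isolated)
Conditions: NiBr2·glyme (5 mol%), i-Pr-BiOX (6 mol%, enantiomer chosen for the 2S product), Zn dust (2 equiv), 7 (1.5 equiv), DMA (0.02 M), 10 °C, 6 added over 8 h
Reagents that add atoms: none
Why: Proposed new method: single-electron reduction of the N-acyloxyphthalimide releases CO2 and primary radical 8, which adds 3-exo-trig to the furanone ketone to give alkoxyl radical 9; β-scission of the ring-fusion bond (the old C2–C4 bond) gives the six-membered radical 10 (Dowd–Beckwith 1,2-acyl shift), which is captured by the divalent arylnickel species formed from zerovalent nickel and the C–I bond of 7, and reductive elimination from trivalent nickel forms the C2–aryl bond. The closest known reaction types are the Dowd–Beckwith ring expansion of 2-(halomethyl) cyclic ketones, the nickel-catalysed reductive decarboxylative arylation of N-acyloxyphthalimides with aryl iodides, and the enantioselective nickel arylation of α-oxy radicals of cyclic ethers; their merger on a coumaranone is what is new. The pyranone ring is not closed by a cyclisation of its own: a transient cyclopropane is closed 3-exo-trig and the five-membered ring grows to six by cleavage of the shared bond. C2 is created in the C–C reductive elimination and should be controlled by the chiral bioxazoline ligand on nickel; the process is stereoconvergent because radical 10 is planar and the stereocentre of racemic 6 is lost. The step needs the acyl shift to outrun capture of 8 by nickel, which low nickel concentration and high dilution favour, and needs scission toward 10 and not back to 8, which the O1 lone pair on C2 and relief of bicyclic strain secure; the C–I bond of 7 should react before the C–Br bond flanked by the methoxy group.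

Step 5
Reactants: 11 (2S)-2-(3-bromo-4-methoxyphenyl)-5,7-dimethoxychroman-4-one
Product: 12 (2S)-5,7-dimethoxy-2-[4-methoxy-3-(4,4,5,5-tetramethyl-1,3,2-dioxaborolan-2-yl)phenyl]chroman-4-one
Conditions: Pd(dppf)Cl2 (5 mol%), KOAc, 1,4-dioxane, 85 °C
Reagents that add atoms: bis(pinacolato)diboron, CC1(C)OB(OC1(C)C)B1OC(C)(C)C(C)(C)O1
Why: Miyaura borylation of the aryl bromide; the weak base KOAc should leave the ketone and the C2 stereocentre of the flavanone untouched.

Step 6
Reactants: 13 (2S)-sakuranetin
Product: 14 (2S)-5-hydroxy-7-methoxy-2-[4-(methoxymethoxy)phenyl]chroman-4-one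
Conditions: MOMCl, i-Pr2NEt, CH2Cl2, 0 °C to rt
Reagents that add atoms: chloromethyl methyl ether, COCCl
Why: Williamson-type alkylation of the more acidic, non-chelated 4'-phenol; the 5-hydroxyl is hydrogen-bonded to the ketone and should stay free, and the mild amine base should not open the flavanone ring.

Step 7
Reactants: 14 (2S)-5-hydroxy-7-methoxy-2-[4-(methoxymethoxy)phenyl]chroman-4-one
Product: 15 (2S)-5-hydroxy-6-iodo-7-methoxy-2-[4-(methoxymethoxy)phenyl]chroman-4-one
Conditions: BnMe3N·ICl2 (1.05 equiv), CaCO3, CH2Cl2/MeOH, rt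
Reagents that add atoms: benzyltrimethylammonium dichloroiodate, C[N+](C)(C)Cc1ccccc1.Cl[I-]Cl
Why: Electrophilic aromatic iodination, which in 5-hydroxy-7-methoxy flavonoids is known to go ortho to the free chelated hydroxyl (C6); the CaCO3 buffer protects the MOM ether and the less activated ring B should not react.

Step 8
Reactants: 12 (2S)-5,7-dimethoxy-2-[4-methoxy-3-(4,4,5,5-tetramethyl-1,3,2-dioxaborolan-2-yl)phenyl]chroman-4-one; 15 (2S)-5-hydroxy-6-iodo-7-methoxy-2-[4-(methoxymethoxy)phenyl]chroman-4-one
Product: 16 (2S)-6-{5-[(2S)-5,7-dimethoxy-4-oxochroman-2-yl]-2-methoxyphenyl}-5-hydroxy-7-methoxy-2-[4-(methoxymethoxy)phenyl]chroman-4-one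
Conditions: Pd(OAc)2 (5 mol%), SPhos (10 mol%), K3PO4, toluene/H2O, 70 °C
Reagents that add atoms: none
Why: Suzuki–Miyaura coupling of a doubly ortho-substituted aryl iodide with an ortho-methoxy aryl boronate, the case the bulky biaryl phosphine SPhos is designed for; the weak base in a two-phase medium should limit base-induced ring opening of the two flavanones.

Step 9
Reactants: 16 (2S)-6-{5-[(2S)-5,7-dimethoxy-4-oxochroman-2-yl]-2-methoxyphenyl}-5-hydroxy-7-methoxy-2-[4-(methoxymethoxy)phenyl]chroman-4-one
Product: 17 (2S)-5-hydroxy-6-{5-[(2S)-5-hydroxy-7-methoxy-4-oxochroman-2-yl]-2-methoxyphenyl}-2-(4-hydroxyphenyl)-7-methoxychroman-4-one (CNP0150873.1)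
Conditions: BCl3 (6 equiv), CH2Cl2, −78 to 0 °C; MeOH quench
Reagents that add atoms: none
Why: BCl3 cleaves the MOM acetal and, through the six-membered chelate with the C4 ketone, only the peri 5-methoxy group, a selectivity established for 5-methoxyflavanones; the three non-chelated aryl methyl ethers and both C2 stereocentres should survive at 0 °C.

**Compound list**

1 | 4,6-dimethoxybenzofuran-3(2H)-one | COc1cc(OC)c2c(c1)OCC2=O | starting material
2 | glyoxylic acid monohydrate (2,2-dihydroxyacetic acid) | OC(O)C(=O)O | starting material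
3 | (Z)-2-(4,6-dimethoxy-3-oxobenzofuran-2(3H)-ylidene)acetic acid | COc1cc(OC)c2c(c1)O/C(=C\C(=O)O)C2=O | intermediate
4 | rac-2-(4,6-dimethoxy-3-oxo-2,3-dihydrobenzofuran-2-yl)acetic acid | COc1cc(OC)c2c(c1)OC(CC(=O)O)C2=O | intermediate
5 | N-hydroxyphthalimide | O=C1c2ccccc2C(=O)N1O | starting material
6 | rac-1,3-dioxoisoindolin-2-yl 2-(4,6-dimethoxy-3-oxo-2,3-dihydrobenzofuran-2-yl)acetate | COc1cc(OC)c2c(c1)OC(CC(=O)ON1C(=O)c3ccccc3C1=O)C2=O | intermediate
7 | 2-bromo-4-iodoanisole (2-bromo-4-iodo-1-methoxybenzene) | COc1ccc(I)cc1Br | starting material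
8 | (4,6-dimethoxy-3-oxo-2,3-dihydrobenzofuran-2-yl)methyl radical (primary alkyl radical, not isolated) | COc1cc(OC)c2c(c1)OC([CH2])C2=O | intermediate
9 | cyclopropane-fused alkoxyl radical: oxygen radical on the former ketone carbon, which is bonded to C2 and to the former exocyclic CH2 (not isolated) | COc1cc(OC)c2c(c1)OC1CC21[O] | intermediate
10 | 5,7-dimethoxy-4-oxochroman-2-yl radical (not isolated) | COc1cc(OC)c2c(c1)O[CH]CC2=O | intermediate
11 | (2S)-2-(3-bromo-4-methoxyphenyl)-5,7-dimethoxychroman-4-one | COc1cc(OC)c2c(c1)O[C@H](c1ccc(OC)c(Br)c1)CC2=O | intermediate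
12 | (2S)-5,7-dimethoxy-2-[4-methoxy-3-(4,4,5,5-tetramethyl-1,3,2-dioxaborolan-2-yl)phenyl]chroman-4-one | COc1cc(OC)c2c(c1)O[C@H](c1ccc(OC)c(B3OC(C)(C)C(C)(C)O3)c1)CC2=O | intermediate
13 | (2S)-sakuranetin, (2S)-5-hydroxy-2-(4-hydroxyphenyl)-7-methoxychroman-4-one | COc1cc2c(c(O)c1)C(=O)C[C@@H](c1ccc(O)cc1)O2 | starting material
14 | (2S)-5-hydroxy-7-methoxy-2-[4-(methoxymethoxy)phenyl]chroman-4-one | COc1cc2c(c(O)c1)C(=O)C[C@@H](c1ccc(OCOC)cc1)O2 | intermediate
15 | (2S)-5-hydroxy-6-iodo-7-methoxy-2-[4-(methoxymethoxy)phenyl]chroman-4-one | COc1cc2c(c(O)c1I)C(=O)C[C@@H](c1ccc(OCOC)cc1)O2 | intermediate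
16 | (2S)-6-{5-[(2S)-5,7-dimethoxy-4-oxochroman-2-yl]-2-methoxyphenyl}-5-hydroxy-7-methoxy-2-[4-(methoxymethoxy)phenyl]chroman-4-one | COc1cc(OC)c2c(c1)O[C@H](c1ccc(OC)c(-c3c(OC)cc4c(c3O)C(=O)C[C@@H](c3ccc(OCOC)cc3)O4)c1)CC2=O | intermediate
17 | (2S)-5-hydroxy-6-{5-[(2S)-5-hydroxy-7-methoxy-4-oxochroman-2-yl]-2-methoxyphenyl}-2-(4-hydroxyphenyl)-7-methoxychroman-4-one (CNP0150873.1) | COc1cc(O)c2c(c1)O[C@H](c1ccc(OC)c(-c3c(OC)cc4c(c3O)C(=O)C[C@@H](c3ccc(O)cc3)O4)c1)CC2=O | target

**Totals and risks**

Total step count: 9. Longest linear sequence: 7 (steps 1, 2, 3, 4, 5, 8, 9).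

Steps most likely to fail:

1. Step 4 (the proposed new method). The unrearranged primary radical may be captured by nickel before the acyl shift, β-hydride elimination at nickel may give the chromone, the ligand may induce poorly, or the active ester may be lost by enol-lactonisation. The fallback uses known chemistry and sets out from 6. Photoreductive decarboxylation (Ru(bpy)3Cl2 cat., Hantzsch ester, blue light, high dilution) should send the same radical through the same Dowd–Beckwith acyl shift and end it by hydrogen-atom transfer, giving 5,7-dimethoxychroman-4-one F1 with the ring expansion retained and no stereocentre. Dehydrogenation with IBX (DMSO, 80 °C) should give 5,7-dimethoxy-4H-chromen-4-one F2. Asymmetric conjugate addition of commercial (3-bromo-4-methoxyphenyl)boronic acid to F2 (Pd(OCOCF3)2, the t-BuPyOx antipode that gives 2S, NH4PF6, H2O, ClCH2CH2Cl, 60 °C) sets C2 under catalyst control and comes back to the route at 11.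

2. Step 8. Oxidative addition and transmetalation at the doubly ortho-substituted iodide may be slow, boronate 12 may protodeboronate, and base may open a flavanone ring and erode a C2 stereocentre. The fallback sets out from 15 and moves the difficult coupling onto a cheap partner used in excess: chemoselective Suzuki–Miyaura coupling of 15 at its C–I bond with commercial (5-bromo-2-methoxyphenyl)boronic acid (Pd(PPh3)4, Na2CO3, DME/H2O, 70 °C) should give (2S)-6-(5-bromo-2-methoxyphenyl)-5-hydroxy-7-methoxy-2-[4-(methoxymethoxy)phenyl]chroman-4-one F3. F3 then takes the place of 7 in the nickel-catalysed ring-expanding arylation of 6 (step 4 conditions, NaI additive for the less reactive bromide), which comes back to the route at 16 and skips steps 5 and 8.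

3. Step 9. Non-chelated methyl ethers may be lost by over-demethylation, or the Lewis acid may open a flavanone ring with loss of configuration on the fully assembled molecule. The fallback sets out from 11 and does the demethylation on the simple monomer: BCl3 (CH2Cl2, −78 to 0 °C) should give (2S)-2-(3-bromo-4-methoxyphenyl)-5-hydroxy-7-methoxychroman-4-one F4. Miyaura borylation as in step 5 should give (2S)-5-hydroxy-7-methoxy-2-[4-methoxy-3-(4,4,5,5-tetramethyl-1,3,2-dioxaborolan-2-yl)phenyl]chroman-4-one F5. Coupling of F5 with 15 as in step 8 should give (2S)-5-hydroxy-6-{5-[(2S)-5-hydroxy-7-methoxy-4-oxochroman-2-yl]-2-methoxyphenyl}-7-methoxy-2-[4-(methoxymethoxy)phenyl]chroman-4-one F6. Mild acid (HCl, MeOH, 40 °C) then removes only the MOM group and comes back to the route at 17.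

Further compounds
F1 | step 4 | 5,7-dimethoxychroman-4-one | COc1cc(OC)c2c(c1)OCCC2=O
F2 | step 4 | 5,7-dimethoxy-4H-chromen-4-one | COc1cc(OC)c2c(c1)OC=CC2=O
F3 | step 8 | (2S)-6-(5-bromo-2-methoxyphenyl)-5-hydroxy-7-methoxy-2-[4-(methoxymethoxy)phenyl]chroman-4-one | COc1ccc(Br)cc1-c1c(OC)cc2c(c1O)C(=O)C[C@@H](c1ccc(OCOC)cc1)O2
F4 | step 9 | (2S)-2-(3-bromo-4-methoxyphenyl)-5-hydroxy-7-methoxychroman-4-one | COc1cc(O)c2c(c1)O[C@H](c1ccc(OC)c(Br)c1)CC2=O
F5 | step 9 | (2S)-5-hydroxy-7-methoxy-2-[4-methoxy-3-(4,4,5,5-tetramethyl-1,3,2-dioxaborolan-2-yl)phenyl]chroman-4-one | COc1cc(O)c2c(c1)O[C@H](c1ccc(OC)c(B3OC(C)(C)C(C)(C)O3)c1)CC2=O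
F6 | step 9 | (2S)-5-hydroxy-6-{5-[(2S)-5-hydroxy-7-methoxy-4-oxochroman-2-yl]-2-methoxyphenyl}-7-methoxy-2-[4-(methoxymethoxy)phenyl]chroman-4-one | COc1cc(O)c2c(c1)O[C@H](c1ccc(OC)c(-c3c(OC)cc4c(c3O)C(=O)C[C@@H](c3ccc(OCOC)cc3)O4)c1)CC2=O
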